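**Retrosynthetic overview**

1. Building blocks: phloroglucinol 1 and isobutyryl chloride 2 (giving acylphloroglucinol 3), (E)-4-methylpent-2-enal 4 and 2,2,4,4-tetramethylcyclobutane-1,3-dione 5; the aromatic ring is bought, not built.
2. First ring-forming operation: two δ-lactone rings at once, by a twofold catalytic asymmetric [3+3] annulation of 3 with 4 (through mono-lactone 6) to bis-dihydrocoumarin 7. The disconnections are Ar–CH(iPr) and lactone O–C(=O); both stereocentres are set here.
3. Second ring-forming operation: both triketone (syncarpic acid) rings at once, by twofold enolate ring expansion of 5 on 7 (through 8) to target 9. In each ring the disconnections are the Cα–C(=O) bond to a carbonyl of 5 and the CMe2–C(=O) bond to the lactone carbonyl; the lactone opens and frees the phenol.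
4. 7 + 2 × 5 equals 9 exactly (C22H28O6 + 2 C8H12O2 = C38H52O10): no protecting groups, no redox adjustment, nothing cleaved.

Assumption: for the tautomer drawn, both CH(iPr) centres of the target are R; the catalyst enantiomer named in step 2 is taken to be the one that gives R centres, to be confirmed on the first run and replaced by its commercial mirror image if the sense is opposite.

**Step 1**
Reactants: 1 phloroglucinol; 2 isobutyryl chloride
Product: 3 2-methyl-1-(2,4,6-trihydroxyphenyl)propan-1-one (isobutyrylphloroglucinol)
Conditions: AlCl3 (4 equiv), PhNO2–CH2Cl2, 0 → 45 °C; ice/1 M HCl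
Reagents that add atoms: none
Why: Friedel–Crafts C-acylation of the triply activated arene, in which the chelated aryl ketone–AlCl3 complex deactivates the ring so that mono-acylation stops cleanly; no stereocentre is formed.

**Step 2**
Reactants: 3 isobutyrylphloroglucinol; 4 (E)-4-methylpent-2-enal (2.6 equiv)
Product: 7 (4R,10R)-bis-lactone (angular bis-dihydrocoumarin), via mono-lactone 6 (not isolated)
Conditions: (5aR,10bS)-N-mesityl-aminoindanol-triazolium chloride (15 mol%), DBU (0.5 equiv), 3,3',5,5'-tetra-tert-butyldiphenoquinone (2.6 equiv), 4 Å MS, toluene–THF (4:1), 0 °C → rt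
Reagents that add atoms: none
Why: Proposed new method: the carbene adds to 4 and the Breslow intermediate is oxidised by the quinone to the α,β-unsaturated acyl azolium, whose β-carbon is attacked by C-3 (then C-5) of the phloroglucinolate (Michael addition or O-addition/Coates–Claisen rearrangement) before the neighbouring phenol oxygen is acylated intramolecularly to close the δ-lactone and release the carbene, the aminoindanol backbone shielding one face of the acyl azolium so that each CH(iPr) centre is set R by catalyst control (a minor-enantiomer event ends up in a separable diastereomer, so 7 is essentially enantiopure after chromatography); closest known reaction type: enantioselective NHC-catalysed [3+3] annulation of enals or ynals with stable enols, naphthols and electron-rich phenols to 4-substituted dihydropyranones and dihydrocoumarins.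

**Step 3**
Reactants: 7 (4R,10R)-bis-lactone; 5 2,2,4,4-tetramethylcyclobutane-1,3-dione (2.4 equiv)
Product: 9 myrtucommulone A, via mono-ring-expanded lactone 8 (not isolated)
Conditions: LiHMDS (3.1 equiv), THF, −78 °C; 5 then LiHMDS (2.4 equiv), −78 → −20 °C; cold 1 M HCl
Reagents that add atoms: none
Why: Proposed new method: each lithium lactone enolate adds to a strained, non-enolisable C=O of 5 (aldol), the cyclobutanolate fragments by strain-releasing retro-aldol to a tertiary ketone enolate held 1,5 to the aryl-ester carbonyl, and Dieckmann closure on that activated lactone expels the phenoxide and gives the 2-substituted syncarpic acid as its stabilised enolate, the two CH(iPr) centres being β to every enolisable carbonyl and therefore untouched; closest known reaction types: nucleophilic ring opening of 5 to 2,2,4-trimethyl-3-oxopentanoyl derivatives, its base-catalysed ring-opening/Dieckmann conversion to hexamethylcyclohexane-1,3,5-trione, and Dieckmann condensations onto aryl esters.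

**Compound list**

1 | phloroglucinol (benzene-1,3,5-triol) | Oc1cc(O)cc(O)c1 | starting material
2 | isobutyryl chloride (2-methylpropanoyl chloride) | CC(C)C(Cl)=O | starting material
3 | 2-methyl-1-(2,4,6-trihydroxyphenyl)propan-1-one | CC(C)C(=O)c1c(O)cc(O)cc1O | intermediate
4 | (E)-4-methylpent-2-enal | CC(C)/C=C/C=O | starting material
5 | 2,2,4,4-tetramethylcyclobutane-1,3-dione | CC1(C)C(=O)C(C)(C)C1=O | starting material
6 | (4R)-5,7-dihydroxy-6-(2-methylpropanoyl)-4-(propan-2-yl)-3,4-dihydro-2H-chromen-2-one (lactone closed through the oxygen para to the acyl group) | CC(C)C(=O)c1c(O)c2[C@@H](C(C)C)CC(=O)Oc2cc1O | intermediate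
7 | (4R,10R)-5-hydroxy-6-(2-methylpropanoyl)-4,10-di(propan-2-yl)-3,4,9,10-tetrahydro-2H,8H-benzo[1,2-b:3,4-b']dipyran-2,8-dione (acylphloroglucinol whose C-3/O-4 and C-5/O-6 are each bridged by –CH(iPr)–CH2–C(=O)–; free chelated 2-OH) | CC(C)C(=O)c1c(O)c2[C@@H](C(C)C)CC(=O)Oc2c3[C@@H](C(C)C)CC(=O)Oc13 | intermediate
8 | (4R)-5,7-dihydroxy-8-[(1R)-1-(2-hydroxy-3,3,5,5-tetramethyl-4,6-dioxocyclohex-1-en-1-yl)-2-methylpropyl]-6-(2-methylpropanoyl)-4-(propan-2-yl)-3,4-dihydro-2H-chromen-2-one (one lactone of 7 expanded, the other intact) | CC(C)C(=O)c1c(O)c2[C@@H](C(C)C)CC(=O)Oc2c([C@H](C3=C(O)C(C)(C)C(=O)C(C)(C)C3=O)C(C)C)c1O | intermediate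
9 | myrtucommulone A, (R,R)-isomer | CC(C)C(=O)c1c(O)c([C@H](C2=C(O)C(C)(C)C(=O)C(C)(C)C2=O)C(C)C)c(O)c([C@H](C2=C(O)C(C)(C)C(=O)C(C)(C)C2=O)C(C)C)c1O | target

**Totals**

Total step count: 3. Longest linear sequence: 3.

**Steps most likely to fail, with fallbacks**

Step 3 (highest risk). 
- After ring opening of 5, the tertiary enolate may be quenched by the newly acidic 3-acyl-lactone proton before the Dieckmann closure. 
- The lactone enolates may also self-condense, or LiHMDS and phenoxides may open 5 directly. 
- Warming the polyanion risks retro-Michael scrambling of the benzylic centres; the quench is therefore cold and dilute, also to avoid acid-driven pyran cyclodehydration. 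
- The second LiHMDS charge is needed because each ring expansion liberates two acidic protons (phenol and triketone) that would otherwise destroy the remaining lactone enolate.

Fallback, setting out from 7 and returning at 9: the roles are reversed so that the last C–C bond formed is the one that creates the stabilised enolate. 5 is opened with NaOMe in MeOH to methyl 2,2,4-trimethyl-3-oxopentanoate F4. F4 is deprotonated at its only enolisable position (LDA, THF, −78 °C, 4.5 equiv) and the tertiary enolate is added to the lithium phenoxide of 7. Claisen acylation by the two aryl-lactone carbonyls opens both lactones and gives the (R,R)-bis(triketo ester) F5. F5 is then closed on both sides by a conventional Dieckmann condensation of the CH2 enolate onto the terminal methyl ester (LiHMDS or KOt-Bu, THF, 0 °C), giving 9.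

Step 2. 
- The acyl azolium may only O-acylate the phenol; the resulting activated aryl enoate should re-enter the cycle, but this is not assured. 
- The second annulation may stall at 6 because the ring is less electron-rich. 
- The quinone may oxidise the phenol. 
- The ee or the sense of induction may be unsatisfactory; at 95:5 selectivity per event about 10% of the material goes to the (4R,10S)/(4S,10R) diastereomers, which are removed at 7. 
- Which ortho oxygen closes each lactone is irrelevant to the outcome, because step 3 opens both lactones.

Fallback, setting out from 3 and returning at 7: the electrophile and activation mode are changed to a non-oxidative conjugate Friedel–Crafts addition. Meldrum's acid and isobutyraldehyde are condensed (piperidinium acetate cat.) to 2,2-dimethyl-5-(2-methylpropylidene)-1,3-dioxane-4,6-dione F2. F2 (2.2 equiv) is added to 3 under a bifunctional cinchona squaramide (10 mol%, CH2Cl2, −20 °C), a reaction type demonstrated for acylphloroglucinols with alkylidene 1,3-dicarbonyls, to give the bis-Michael adduct F3. Heating F3 (toluene, 90 °C) closes both lactones with loss of acetone and CO2 and gives 7. If the ee is short, 7 is upgraded by crystallisation or chiral SFC.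

Step 1. O-acylation or di-C-acylation and a difficult aluminium work-up can lower the yield.

Fallback, setting out from 1 and returning at 3: a Hoesch reaction. 1 and isobutyronitrile with ZnCl2 and HCl gas in Et2O at 0 °C precipitate 2-methyl-1-(2,4,6-trihydroxyphenyl)propan-1-iminium chloride F1, which is hydrolysed in boiling water to 3.

**Further compounds**

F1 | step 1 | 2-methyl-1-(2,4,6-trihydroxyphenyl)propan-1-iminium chloride | CC(C)C(=[NH2+])c1c(O)cc(O)cc1O.[Cl-]
F2 | step 2 | 2,2-dimethyl-5-(2-methylpropylidene)-1,3-dioxane-4,6-dione | CC(C)C=C1C(=O)OC(C)(C)OC1=O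
F3 | step 2 | 1-{3,5-bis[1-(2,2-dimethyl-4,6-dioxo-1,3-dioxan-5-yl)-2-methylpropyl]-2,4,6-trihydroxyphenyl}-2-methylpropan-1-one (S,S by CIP; same spatial arrangement as in 7) | CC(C)C(=O)c1c(O)c([C@@H](C(C)C)C2C(=O)OC(C)(C)OC2=O)c(O)c([C@@H](C(C)C)C2C(=O)OC(C)(C)OC2=O)c1O
F4 | step 3 | methyl 2,2,4-trimethyl-3-oxopentanoate | COC(=O)C(C)(C)C(=O)C(C)C
F5 | step 3 | (R,R)-bis(triketo ester): 3 carrying at C-3 and C-5 a –CH(iPr)–CH2–CO–CMe2–CO–CMe2–CO2Me chain | CC(C)C(=O)c1c(O)c([C@@H](C(C)C)CC(=O)C(C)(C)C(=O)C(C)(C)C(=O)OC)c(O)c([C@@H](C(C)C)CC(=O)C(C)(C)C(=O)C(C)(C)C(=O)OC)c1O
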